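# Proposed synthesis of 2-[(3R,5R)-3,5-dimethyl-5-[(2R)-2-methyl-10-phenyldecyl]-1,2-dioxolan-3-yl]acetic acid by late O–O ring closure of a syn-1,3-diol

Atom labels used throughout: ring atoms O1–O2–C3–C4–C5; the acetic acid arm is C2 (CH2) and C1 (carboxyl carbon); the side chain on C5 is C1' to C10' (C2' bears the methyl group, C10' the phenyl ring).

## Analysis of the target

Target 25 is a 3,3,5,5-tetrasubstituted 1,2-dioxolane. C3 carries a methyl group and the C2–C1 acetic acid arm; C5 carries a methyl group and the (2R)-2-methyl-10-phenyldecyl chain. There are three stereocentres, C3 (R), C5 (R) and C2' (R). The two ring methyl groups are cis, and C2' lies 1,3 to C5 across the flexible C1' methylene, too remote to steer reactions at the ring. The O1–O2 bond is the sensitive group: it does not survive catalytic hydrogenation, aluminium hydrides or organometallic reagents, so all reductive chemistry must be finished before it exists. The ring has no hydrogen on C3 or C5, which should make it tolerant of base, fluoride and mild oxidants. The difficulty is that both ring carbons are quaternary and oxygen-bearing, are differentiated only by methyl against CH2R, and are normally joined to peroxide oxygen through tertiary radicals or cations that lose configuration. The strategy rests on the fact that C3 and C5 are both tertiary carbinol carbons linked by the single methylene C4. Cutting O1–O2 therefore uncovers a syn-1,3-diol whose centres can be set by alcohol chemistry and carried into the peroxide without touching a C–O bond.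

## Retrosynthetic reasoning

**C1 oxidation level (25 from 23 via 24, 23 from 22).** The carboxyl group is introduced last by oxidation of the primary alcohol 23 through aldehyde 24, and 23 comes from silyl ether 22 by desilylation. A free acid or aldehyde at C1 would not survive an oxidative O–O closure: a carboxylate would bind the oxidant and decarboxylate, and a β-oxygenated aldehyde can eliminate. The silyl ether is inert. The forward steps only have to spare a peroxide that has no α-hydrogen.

**O1–O2 (22 from 20 via 21).** This is the only ring bond whose formation leaves all four bonds at C3 and at C5 untouched. Any C–O disconnection passes through a tertiary radical or cation at a ring carbon and gives up the configuration. Cutting O1–O2 turns the peroxide problem into the synthesis of the syn diol 20. The forward reaction has to remove two electrons and two protons from the two hydroxyl groups and join the oxygens, through the cyclic iodane 21, faster than the oxygen-centred intermediates fragment.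

**C3 carbinol (20 from 19, 19 from 18, 18 from 17).** Silyl ether 20 is the primary-selective silylation product of triol 19. In 19 the C3–O bond and the C2–H bond are traced back to epoxy alcohol 18 and from there to the (E)-allylic alcohol 17. A reagent-controlled Katsuki–Sharpless epoxidation is chosen because the existing C5 centre is a quaternary carbinol whose two arms (methyl and CH2) are too similar to bias a substrate-controlled addition to a C3 ketone. Directed hydride opening at C2 then leaves the C3–O bond, and with it the new configuration, intact.

**C3–CH3 and C2–C1 (17 from 15 via 16).** Both bonds are cut at once, leading to terminal alkyne 15. Syn methylalumination places the methyl group on C3 and the metal on C2 with defined E geometry (alkenylalane 16), and hydroxymethylation adds C1. The E geometry is what the epoxidation needs for clean facial selection.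

**C3–C2 (15 from 14, 14 from 13).** The alkyne carbon C2 is removed in a one-carbon homologation of aldehyde 14, which is the selectively oxidised primary alcohol of 1,3-diol 13. This makes the sequence iterative: the 3-hydroxy-3-methylalkan-1-ol produced by one cycle is the substrate for the next.

**C5 carbinol and chain saturation (13 from 12, 12 from 11, 11 from 10).** The same epoxidation and hydride opening, applied to allylic alcohol 10, set C5. The chain double bond left by the olefination is hydrogenated at diol 12. This is the first intermediate that has no alkyne, allylic alcohol or epoxide to protect, and it lies well before the peroxide.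

**C5–CH3 and C4–C3 (10 from 8 via 9).** A first methylalumination and hydroxymethylation of alkyne 8, through alkenylalane 9, builds the trisubstituted allylic alcohol.

**Chain and chiral pool (8 from 6 and 2 via 7, 6 from 4 via 5, 4 from 3, 2 from 1).** The C5'=C6' bond is cut by a Wittig disconnection into aldehyde 6 and phosphonium salt 2 (ylide 7), the latter from bromide 1. Aldehyde 6 is the ozonolysis product (ozonide 5) of enyne 4, and 4 is the one-carbon alkyne homologue of (R)-citronellal 3. In this mapping the aldehyde carbon of 3 becomes C5, its CH2 becomes C1', its stereocentre is C2' with the correct configuration, and its prenyl end supplies C3'–C5'.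

## Alternatives that were turned down

**Alternative 1:** Both exocyclic C–C bonds at the peroxide carbons (C3–C2 and C5–C1') are cut. This leads to the bis(peroxyketal) 3,5-dimethoxy-3,5-dimethyl-1,2-dioxolane A1 and the 1,3-bis-nucleophile trimethyl{[3-(trimethylsilyl)prop-1-en-2-yl]oxy}silane A2. In the forward step a silyl triflate Lewis acid would ionise A1 twice, and A2 would trap the two peroxycarbenium ions in turn as allylsilane and as silyl enol ether. This closes a six-membered carbocycle across the dioxolane and gives the meso ketone (1R,5S)-1,5-dimethyl-6,7-dioxabicyclo[3.2.1]octan-3-one A3.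
- For: the bridged bicycle can only form with the two methyl groups cis. The relative configuration at C3 and C5 is therefore fixed by geometry, and on this point the alternative is stronger than any acyclic approach, the chosen one included. Peroxycarbenium substitution is established chemistry, and the ring is reached in very few steps.
- Against: A3 is achiral, so the absolute configuration must come from an enantioselective desymmetrisation, for instance a Baeyer–Villiger insertion that tells the two CH2–C(=O) arms apart. After ring cleavage the C1'–C10' chain and its C2' stereocentre must still be grown from a one-carbon stub on C5, at a neopentyl position. Only reactions that spare the O–O bond may be used, which excludes organomagnesium and organocopper reagents, hydrides and hydrogenation.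
- Comparison: the peroxide would be carried through many steps, and two of the three stereochemical questions (absolute sense and C2') stay open. The chosen route gives up the geometric lock but sets C3, C5 and C2' independently and forms the peroxide two steps from the end.

**Alternative 2:** The C5–O1 and C3–O2 bonds are cut, leading to the vinylcyclopropane 1-ethenyl-1,2-dimethyl-2-[(2R)-2-methyl-10-phenyldecyl]cyclopropane A4. In the forward step an arylthiyl radical adds to the vinyl group under air, and the cyclopropylcarbinyl radical opens by cleaving the bond between the two quaternary carbons. The tertiary radical at C5 captures dioxygen, and the peroxyl radical closes 5-exo onto C3 with loss of the thiyl radical. The product is (3R,5R)-3-ethenyl-3,5-dimethyl-5-[(2R)-2-methyl-10-phenyldecyl]-1,2-dioxolane A5, whose vinyl group would be converted into the acetic acid arm by anti-Markovnikov hydration and oxidation.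
- For: both C–O bonds and the ring form in one catalytic radical chain from air, and the configuration of A4 does not matter because it is erased. In ring-forming efficiency and precedent for this reaction type it is stronger than the chosen key step.
- Against: erasing configuration is the weakness for this target. C5 passes through a planar tertiary radical flanked by methyl and two CH2 groups, and the closure has to create a second quaternary centre at C3 by attack on the more substituted alkene carbon. Neither the absolute configuration nor the cis relationship is controlled, and with the fixed C2' centre up to four diastereomers that differ only at remote quaternary carbons are expected. A tetrasubstituted vinylcyclopropane with the full chain is itself several steps away.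
- Comparison: shorter at the ring, but the single stereoisomer would have to be obtained by separation. The chosen route offers defined configuration at both ring carbons at the cost of a longer approach and an unproven closure.

**Alternative 3:** The C4–C5 and C3–O2 bonds are cut, leading to the chain ketone (4R)-4-methyl-12-phenyldodecan-2-one A6, its silyl peroxyketal triethyl{[(4R)-2-methoxy-4-methyl-12-phenyldodecan-2-yl]peroxy}silane A7, and methyl 3-methylbut-3-enoate A8. In the forward step a tin Lewis acid ionises A7 to a peroxycarbenium ion. The 1,1-disubstituted alkene A8 adds to it to form C4–C5, and the tertiary cation so produced is captured by the silyl peroxide oxygen to close the ring. The product is methyl 2-[(3R,5R)-3,5-dimethyl-5-[(2R)-2-methyl-10-phenyldecyl]-1,2-dioxolan-3-yl]acetate A9, one saponification from the target.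
- For: this is the most convergent and the shortest plan. The whole skeleton, the ring and the correct oxidation level at C1 arrive in one precedented step from a ketone a few steps from citronellal and a simple alkene. In step economy and in the reliability of the ring-forming reaction it is clearly stronger than the chosen route.
- Against: the peroxycarbenium ion is planar at C5, and its only stereochemical neighbour is C2', two bonds away on a freely rotating chain. C3 is formed by capture of a tertiary cation whose substituents (methyl, CH2CO2Me) differ little. Little control of either the absolute or the relative configuration can be expected, and the desired isomer would be one of up to four close-running diastereomers.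
- Comparison: Alternative 3 gives the compound quickly as a mixture. The chosen route trades about twice the step count and an unprecedented key step for reagent-controlled, independently assignable configuration at C3 and C5.

Key step: step 15

Remark on the chemistry: commercial (R)-citronellal and D-(−)-diethyl tartrate of high enantiomeric purity are assumed; the cis arrangement of the ring methyl groups in the target corresponds to the syn diol, which is what two epoxidations of the same sense deliver.

## Route

**Step 1**
Reactants: 1 (5-bromopentyl)benzene
Product: 2 triphenyl(5-phenylpentyl)phosphonium bromide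
Conditions: PPh3, MeCN, reflux
Reagents that add atoms: triphenylphosphine, c1ccc(cc1)P(c1ccccc1)c1ccccc1
Why: SN2 quaternisation of an unhindered primary bromide by the phosphine; the salt should crystallise and be dried before use in the Wittig reaction.

**Step 2**
Reactants: 3 (R)-citronellal
Product: 4 (4R)-4,8-dimethylnon-7-en-1-yne
Conditions: dimethyl (1-diazo-2-oxopropyl)phosphonate, K2CO3, MeOH, 0 °C to rt
Reagents that add atoms: dimethyl (1-diazo-2-oxopropyl)phosphonate, CC(=O)C(=[N+]=[N-])P(=O)(OC)OC
Why: Seyferth–Gilbert homologation in the Ohira–Bestmann variant converts the aldehyde into the terminal alkyne with one added carbon; the stereocentre is β to the carbonyl and cannot epimerise under the mild base.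

**Step 3**
Reactants: 4 (4R)-4,8-dimethylnon-7-en-1-yne
Product: 6 (4R)-4-methylhept-6-ynal, via secondary ozonide 5 (not isolated)
Conditions: O3, CH2Cl2, −78 °C (Sudan Red 7B end point); PPh3, −78 °C to rt
Reagents that add atoms: ozone, [O-][O+]=O
Why: Ozonolysis with reductive work-up; the electron-rich trisubstituted alkene reacts far faster with ozone than the terminal alkyne, and the dye indicator stops the addition once the alkene is consumed.

**Step 4**
Reactants: 6 (4R)-4-methylhept-6-ynal; 2 triphenyl(5-phenylpentyl)phosphonium bromide
Product: 8 (4R,7Z)-4-methyl-12-phenyldodec-7-en-1-yne, via phosphorus ylide 7 (not isolated)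
Conditions: 2, NaN(SiMe3)2, THF, 0 °C; then 6, −78 °C to rt
Reagents that add atoms: none
Why: Wittig olefination with a non-stabilised ylide under salt-free conditions should give mainly the Z alkene and completes the C2'–C10' chain; the geometry is irrelevant because the alkene is hydrogenated in step 8, and the ylide is not basic enough to consume the alkyne C–H.

**Step 5**
Reactants: 8 (4R,7Z)-4-methyl-12-phenyldodec-7-en-1-yne
Product: 10 (2E,5R,8Z)-3,5-dimethyl-13-phenyltrideca-2,8-dien-1-ol, via alkenylalane 9 (not isolated)
Conditions: AlMe3, (C5H5)2ZrCl2 (20 mol %), CH2Cl2, 0 °C to rt; then (CH2O)n, THF, 0 °C to rt; aq. KNaC4H4O6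
Reagents that add atoms: trimethylaluminium, C[Al](C)C; formaldehyde (from paraformaldehyde), C=O
Why: Negishi zirconium-catalysed carboalumination adds methyl and aluminium syn across the terminal alkyne with the metal on the terminal carbon, which fixes the E geometry; the alkenyl–aluminium bond then adds to formaldehyde with retention, and the internal Z alkene does not take part.

**Step 6**
Reactants: 10 (2E,5R,8Z)-3,5-dimethyl-13-phenyltrideca-2,8-dien-1-ol
Product: 11 [(2R,3R)-3-methyl-3-[(2R,5Z)-2-methyl-10-phenyldec-5-en-1-yl]oxiran-2-yl]methanol
Conditions: Ti(OiPr)4 (10 mol %), D-(−)-diethyl tartrate (12 mol %), t-BuOOH, 4 Å MS, CH2Cl2, −20 °C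
Reagents that add atoms: tert-butyl hydroperoxide, CC(C)(C)OO
Why: Katsuki–Sharpless asymmetric epoxidation; with D-(−)-tartrate an (E)-3,3-disubstituted allylic alcohol is epoxidised in the same sense as geraniol to the (2R,3R) epoxide, which sets the future C5 under reagent control independent of the remote chain centre; the isolated Z alkene is not epoxidised by the titanium–peroxide system.

**Step 7**
Reactants: 11 [(2R,3R)-3-methyl-3-[(2R,5Z)-2-methyl-10-phenyldec-5-en-1-yl]oxiran-2-yl]methanol
Product: 12 (3R,5R,8Z)-3,5-dimethyl-13-phenyltridec-8-ene-1,3-diol
Conditions: NaAlH2(OCH2CH2OMe)2, THF, 0 °C to rt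
Reagents that add atoms: none
Why: Directed reductive opening of a 2,3-epoxy alcohol: the alkoxy-bound aluminium hydride delivers hydride intramolecularly to the less hindered carbon next to the carbinol, giving the 1,3-diol; the tertiary C–O bond is not broken, so its configuration is retained.

**Step 8**
Reactants: 12 (3R,5R,8Z)-3,5-dimethyl-13-phenyltridec-8-ene-1,3-diol
Product: 13 (3R,5R)-3,5-dimethyl-13-phenyltridecane-1,3-diol
Conditions: H2 (1 atm), 10% Pd on carbon, EtOAc, rt
Reagents that add atoms: none
Why: Heterogeneous catalytic hydrogenation of the disubstituted alkene; the benzene ring and the alcohols are inert under these conditions, and any E isomer from step 4 converges on the same product.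

**Step 9**
Reactants: 13 (3R,5R)-3,5-dimethyl-13-phenyltridecane-1,3-diol
Product: 14 (3R,5R)-3-hydroxy-3,5-dimethyl-13-phenyltridecanal
Conditions: TEMPO (10 mol %), PhI(OAc)2, CH2Cl2, rt
Reagents that add atoms: none
Why: Oxoammonium-mediated oxidation is selective for the primary alcohol, the tertiary one cannot be oxidised, and the anhydrous conditions stop at the aldehyde; the β-hydroxy aldehyde should be used directly in step 10.

**Step 10**
Reactants: 14 (3R,5R)-3-hydroxy-3,5-dimethyl-13-phenyltridecanal
Product: 15 (4R,6R)-4,6-dimethyl-14-phenyltetradec-1-yn-4-ol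
Conditions: dimethyl (1-diazo-2-oxopropyl)phosphonate, K2CO3, MeOH, 0 °C to rt
Reagents that add atoms: dimethyl (1-diazo-2-oxopropyl)phosphonate, CC(=O)C(=[N+]=[N-])P(=O)(OC)OC
Why: A second Ohira–Bestmann homologation turns the aldehyde carbon (the future C3) into the internal carbon of a terminal alkyne; the mild carbonate base at low temperature is chosen to keep retro-aldol cleavage of the β-hydroxy aldehyde slow relative to the homologation.

**Step 11**
Reactants: 15 (4R,6R)-4,6-dimethyl-14-phenyltetradec-1-yn-4-ol
Product: 17 (2E,5R,7R)-3,5,7-trimethyl-15-phenylpentadec-2-ene-1,5-diol, via alkenylalane alkoxide 16 (not isolated)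
Conditions: AlMe3 (excess), (C5H5)2ZrCl2 (30 mol %), CH2Cl2, 0 °C to rt; then (CH2O)n, THF, 0 °C to rt; aq. KNaC4H4O6
Reagents that add atoms: trimethylaluminium, C[Al](C)C; formaldehyde (from paraformaldehyde), C=O
Why: Negishi carboalumination of a homopropargylic alcohol, which reacts as its aluminium alkoxide after loss of methane, again gives syn methyl–aluminium addition with E geometry, and capture by formaldehyde installs C1; this places the C3 methyl group and the allylic alcohol needed for the next epoxidation in one operation.

**Step 12**
Reactants: 17 (2E,5R,7R)-3,5,7-trimethyl-15-phenylpentadec-2-ene-1,5-diol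
Product: 18 (2R,4R)-1-[(2R,3R)-3-(hydroxymethyl)-2-methyloxiran-2-yl]-2,4-dimethyl-12-phenyldodecan-2-ol
Conditions: Ti(OiPr)4 (1.0 equiv), D-(−)-diethyl tartrate (1.2 equiv), t-BuOOH, 4 Å MS, CH2Cl2, −20 °C
Reagents that add atoms: tert-butyl hydroperoxide, CC(C)(C)OO
Why: A second Katsuki–Sharpless epoxidation with the same D-(−)-tartrate gives the (2R,3R) epoxide and so sets the future C3 in the sense that makes the 1,3-diol syn; a full equivalent of the titanium–tartrate complex is used because the hindered tertiary hydroxyl can bind titanium without being an allylic alcohol itself.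

**Step 13**
Reactants: 18 (2R,4R)-1-[(2R,3R)-3-(hydroxymethyl)-2-methyloxiran-2-yl]-2,4-dimethyl-12-phenyldodecan-2-ol
Product: 19 (3S,5R,7R)-3,5,7-trimethyl-15-phenylpentadecane-1,3,5-triol
Conditions: NaAlH2(OCH2CH2OMe)2 (excess), THF, 0 °C to rt
Reagents that add atoms: none
Why: The same directed hydride opening as in step 7 delivers hydride to C2 and leaves the C3–O bond untouched, so the triol has both tertiary carbinols in the syn relationship (C3 becomes S only because the substituent priorities change).

**Step 14**
Reactants: 19 (3S,5R,7R)-3,5,7-trimethyl-15-phenylpentadecane-1,3,5-triol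
Product: 20 (3S,5R,7R)-1-[(tert-butyldimethylsilyl)oxy]-3,5,7-trimethyl-15-phenylpentadecane-3,5-diol
Conditions: t-BuMe2SiCl, imidazole, CH2Cl2, 0 °C
Reagents that add atoms: tert-butyldimethylsilyl chloride, CC(C)(C)[Si](C)(C)Cl
Why: Silylation with a bulky chlorosilane is selective for the primary hydroxyl over the two tertiary ones, which masks the only oxidisable C–H-bearing alcohol before the key step.

**Step 15**
Reactants: 20 (3S,5R,7R)-1-[(tert-butyldimethylsilyl)oxy]-3,5,7-trimethyl-15-phenylpentadecane-3,5-diol
Product: 22 tert-butyl{2-[(3S,5R)-3,5-dimethyl-5-[(2R)-2-methyl-10-phenyldecyl]-1,2-dioxolan-3-yl]ethoxy}dimethylsilane, via cyclic dialkoxy-λ3-iodane 21 (not isolated)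
Conditions: PhI(OAc)2 (1.2 equiv), K2CO3 (3 equiv), 4 Å MS, CH2Cl2, rt, dark; then 390 nm LED, −20 °C
Reagents that add atoms: none
Why: Proposed new method: exchange of both tertiary hydroxyls onto trivalent iodine, driven by K2CO3 removing acetic acid, should give the six-membered 1,3,2-dioxaiodinane 21, which holds the oxygen atoms of C3 and C5 on one iodine centre. Near-UV light cleaves one weak hypervalent I–O bond; the alkoxyl radical so formed sits next to an O–I(Ph) unit with only a feeble I–O bond left, so homolytic substitution at that oxygen joins O1 to O2 and expels iodobenzene, which amounts to collapse of a singlet 1,3-dioxyl pair (the reverse of O–O homolysis of a dioxolane), and a concerted apical–equatorial ligand coupling at iodine would end at the same product. The closest known reaction types are the Pb(OAc)4 closure of 1,3-bis(hydroperoxides) to 1,2-dioxolanes, which also runs through two tethered tertiary oxygen radicals, the release of alkoxyl radicals from tertiary alkoxy-λ3-iodanes, and aryl-λ3-iodane-mediated N–N and N–O ring closures. The dioxolane closes by ring contraction of the six-membered iodane chelate, formally a 5-exo substitution at oxygen with iodine as the leaving atom. No stereocentre is made: no C–O bond is touched, so C5 and C3 keep the configurations set in steps 6 and 12, and the syn diol maps onto the cis-3,5-dimethyl dioxolane. The step needs O–O coupling to outrun β-scission at C3 or C5 and 1,5-hydrogen transfer from C6–H or C8–H (pentadecane numbering of 20); the 1,3 tether, the weak residual I–O bond and the low temperature should favour the activation-free collapse over these activated unimolecular decays. Enthalpically the exchange of two hypervalent I–O bonds for one O–O bond is close to neutral, and release of iodobenzene provides the driving force.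

**Step 16**
Reactants: 22 tert-butyl{2-[(3S,5R)-3,5-dimethyl-5-[(2R)-2-methyl-10-phenyldecyl]-1,2-dioxolan-3-yl]ethoxy}dimethylsilane
Product: 23 2-[(3S,5R)-3,5-dimethyl-5-[(2R)-2-methyl-10-phenyldecyl]-1,2-dioxolan-3-yl]ethan-1-ol
Conditions: Bu4NF, AcOH, THF, 0 °C to rt
Reagents that add atoms: none
Why: Fluoride-mediated desilylation, buffered with acetic acid; the peroxide carries no hydrogen on C3 or C5 and therefore cannot undergo base-induced fragmentation.

**Step 17**
Reactants: 23 2-[(3S,5R)-3,5-dimethyl-5-[(2R)-2-methyl-10-phenyldecyl]-1,2-dioxolan-3-yl]ethan-1-ol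
Product: 25 2-[(3R,5R)-3,5-dimethyl-5-[(2R)-2-methyl-10-phenyldecyl]-1,2-dioxolan-3-yl]acetic acid, via peroxy aldehyde 24 (not isolated)
Conditions: TEMPO (20 mol %), PhI(OAc)2 (2.5 equiv), MeCN/H2O 1:1, rt
Reagents that add atoms: water, O
Why: Oxoammonium oxidation in aqueous acetonitrile takes the primary alcohol to the aldehyde and, through its hydrate, on to the carboxylic acid in one flask under near-neutral conditions; the dialkyl peroxide and the alkylbenzene are not attacked, and the β-peroxy aldehyde is not isolated (C3 becomes R only by the change in substituent priorities).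

## Compound list

1 | (5-bromopentyl)benzene | BrCCCCCc1ccccc1 | starting material
2 | triphenyl(5-phenylpentyl)phosphonium bromide | [Br-].c1ccc(cc1)CCCCC[P+](c1ccccc1)(c1ccccc1)c1ccccc1 | intermediate
3 | (R)-citronellal, (3R)-3,7-dimethyloct-6-enal | C[C@H](CCC=C(C)C)CC=O | starting material
4 | (4R)-4,8-dimethylnon-7-en-1-yne | C#CC[C@H](C)CCC=C(C)C | intermediate
5 | 3,3-dimethyl-5-[(3R)-3-methylhex-5-yn-1-yl]-1,2,4-trioxolane (secondary ozonide, both configurations at the acetal carbon) | C#CC[C@H](C)CCC1OOC(C)(C)O1 | intermediate (not isolated)
6 | (4R)-4-methylhept-6-ynal | C#CC[C@H](C)CCC=O | intermediate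
7 | triphenyl(5-phenylpentylidene)-λ5-phosphane (ylide) | C(CCCCc1ccccc1)=P(c1ccccc1)(c1ccccc1)c1ccccc1 | intermediate (not isolated)
8 | (4R,7Z)-4-methyl-12-phenyldodec-7-en-1-yne | C#CC[C@H](C)CC/C=C\CCCCc1ccccc1 | intermediate
9 | [(1E,4R,7Z)-2,4-dimethyl-12-phenyldodeca-1,7-dien-1-yl]dimethylalumane | C[Al](C)/C=C(\C)C[C@H](C)CC/C=C\CCCCc1ccccc1 | intermediate (not isolated)
10 | (2E,5R,8Z)-3,5-dimethyl-13-phenyltrideca-2,8-dien-1-ol | OC/C=C(\C)C[C@H](C)CC/C=C\CCCCc1ccccc1 | intermediate
11 | [(2R,3R)-3-methyl-3-[(2R,5Z)-2-methyl-10-phenyldec-5-en-1-yl]oxiran-2-yl]methanol | OC[C@H]1O[C@]1(C)C[C@H](C)CC/C=C\CCCCc1ccccc1 | intermediate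
12 | (3R,5R,8Z)-3,5-dimethyl-13-phenyltridec-8-ene-1,3-diol | OCC[C@](C)(O)C[C@H](C)CC/C=C\CCCCc1ccccc1 | intermediate
13 | (3R,5R)-3,5-dimethyl-13-phenyltridecane-1,3-diol | OCC[C@](C)(O)C[C@H](C)CCCCCCCCc1ccccc1 | intermediate
14 | (3R,5R)-3-hydroxy-3,5-dimethyl-13-phenyltridecanal | O=CC[C@](C)(O)C[C@H](C)CCCCCCCCc1ccccc1 | intermediate
15 | (4R,6R)-4,6-dimethyl-14-phenyltetradec-1-yn-4-ol | C#CC[C@](C)(O)C[C@H](C)CCCCCCCCc1ccccc1 | intermediate
16 | [(1E,4R,6R)-4-[(dimethylalumanyl)oxy]-2,4,6-trimethyl-14-phenyltetradec-1-en-1-yl]dimethylalumane | C[Al](C)/C=C(\C)C[C@](C)(O[Al](C)C)C[C@H](C)CCCCCCCCc1ccccc1 | intermediate (not isolated)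
17 | (2E,5R,7R)-3,5,7-trimethyl-15-phenylpentadec-2-ene-1,5-diol | OC/C=C(\C)C[C@](C)(O)C[C@H](C)CCCCCCCCc1ccccc1 | intermediate
18 | (2R,4R)-1-[(2R,3R)-3-(hydroxymethyl)-2-methyloxiran-2-yl]-2,4-dimethyl-12-phenyldodecan-2-ol | OC[C@H]1O[C@]1(C)C[C@](C)(O)C[C@H](C)CCCCCCCCc1ccccc1 | intermediate
19 | (3S,5R,7R)-3,5,7-trimethyl-15-phenylpentadecane-1,3,5-triol | OCC[C@](C)(O)C[C@](C)(O)C[C@H](C)CCCCCCCCc1ccccc1 | intermediate
20 | (3S,5R,7R)-1-[(tert-butyldimethylsilyl)oxy]-3,5,7-trimethyl-15-phenylpentadecane-3,5-diol | C[C@H](CCCCCCCCc1ccccc1)C[C@](O)(C)C[C@](C)(CCO[Si](C)(C)C(C)(C)C)O | intermediate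
21 | tert-butyl{2-[(4S,6R)-4,6-dimethyl-6-[(2R)-2-methyl-10-phenyldecyl]-2-phenyl-1,3,2λ3-dioxaiodinan-4-yl]ethoxy}dimethylsilane | C[C@H](CCCCCCCCc1ccccc1)C[C@]1(C)C[C@](C)(CCO[Si](C)(C)C(C)(C)C)OI(c2ccccc2)O1 | intermediate (not isolated)
22 | tert-butyl{2-[(3S,5R)-3,5-dimethyl-5-[(2R)-2-methyl-10-phenyldecyl]-1,2-dioxolan-3-yl]ethoxy}dimethylsilane | C[C@H](CCCCCCCCc1ccccc1)C[C@]1(C)C[C@](C)(CCO[Si](C)(C)C(C)(C)C)OO1 | intermediate
23 | 2-[(3S,5R)-3,5-dimethyl-5-[(2R)-2-methyl-10-phenyldecyl]-1,2-dioxolan-3-yl]ethan-1-ol | C[C@H](CCCCCCCCc1ccccc1)C[C@]1(C)C[C@](C)(CCO)OO1 | intermediate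
24 | 2-[(3R,5R)-3,5-dimethyl-5-[(2R)-2-methyl-10-phenyldecyl]-1,2-dioxolan-3-yl]acetaldehyde | C[C@H](CCCCCCCCc1ccccc1)C[C@]1(C)C[C@](C)(CC=O)OO1 | intermediate (not isolated)
25 | 2-[(3R,5R)-3,5-dimethyl-5-[(2R)-2-methyl-10-phenyldecyl]-1,2-dioxolan-3-yl]acetic acid | C[C@H](CCCCCCCCc1ccccc1)C[C@]1(C)C[C@](C)(CC(=O)O)OO1 | target

## Step count and risk

Total step count: 17. Longest linear sequence: 16 steps (steps 2 to 17, from (R)-citronellal 3); step 1 is a one-step side branch.

**Step 15 (key step, proposed new method).**
- What may go wrong: ligand exchange at two hindered tertiary hydroxyls may not proceed, so the diol is simply recovered. If it does proceed, oxygen–oxygen coupling may lose to fragmentation of the tertiary alkoxyl radical (β-scission to a methyl ketone and a carbon radical) or to 1,5-hydrogen abstraction from the chain followed by ether formation. Each oxygen-centred radical has several such exits, and the coupling has no precedent.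
- Fallback (known chemistry; the diol approach is abandoned and the peroxide is built by peroxyketal substitution): the fallback sets out from alkyne 15.
  - Metal-catalysed Markovnikov hydration (for example Ph3PAuCl/AgOTf in aqueous dioxane) gives (4R,6R)-4-hydroxy-4,6-dimethyl-14-phenyltetradecan-2-one F1.
  - 50% H2O2 with catalytic H2SO4 converts this β-hydroxy ketone into 3,5-dimethyl-5-[(2R)-2-methyl-10-phenyldecyl]-1,2-dioxolan-3-ol F2.
  - MeOH with TsOH gives 3-methoxy-3,5-dimethyl-5-[(2R)-2-methyl-10-phenyldecyl]-1,2-dioxolane F3.
  - TiCl4 and 1-ethoxy-1-(trimethylsilyloxy)ethene in CH2Cl2 at −78 °C substitute the methoxy group through the peroxycarbenium ion. The (3R,5R) isomer, ethyl 2-[(3R,5R)-3,5-dimethyl-5-[(2R)-2-methyl-10-phenyldecyl]-1,2-dioxolan-3-yl]acetate F4, is separated from its ring diastereomers by preparative HPLC.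
  - Saponification with LiOH in aqueous THF returns to the route at target 25.
  - This fallback gives up the stereochemical advantage of the main route: the tertiary C–O bond ionises during peroxide formation and the substitution at C3 is only substrate-biased, so the target would be reached by separation.

**Step 10.**
- What may go wrong: retro-aldol cleavage or dehydration of the tertiary β-hydroxy aldehyde under carbonate in methanol may compete with the homologation.
- Fallback (the tertiary hydroxyl is masked before the aldehyde is made): the fallback sets out from diol 13.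
  - Et3SiOTf and 2,6-lutidine give (3R,5R)-3,5-dimethyl-13-phenyl-1,3-bis[(triethylsilyl)oxy]tridecane F5.
  - Swern conditions ((COCl)2, DMSO, Et3N) cleave and oxidise only the primary silyl ether to (3R,5R)-3,5-dimethyl-13-phenyl-3-[(triethylsilyl)oxy]tridecanal F6.
  - Ohira–Bestmann homologation gives triethyl{[(4R,6R)-4,6-dimethyl-14-phenyltetradec-1-yn-4-yl]oxy}silane F7.
  - Bu4NF returns to the route at 15.

**Step 11.**
- What may go wrong: capture of the alkenylalane by paraformaldehyde may be incomplete in the presence of the aluminium alkoxide, so that protodemetalation to the 2-methyl-1-alkene takes over.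
- Fallback (acylation and reduction in place of direct hydroxymethylation): the fallback sets out from 15. After the same carboalumination the alkenylalane is trapped with ethyl chloroformate, which reacts readily with alkenylalanes, to give ethyl (2E,5R,7R)-5-hydroxy-3,5,7-trimethyl-15-phenylpentadec-2-enoate F8. Reduction with i-Bu2AlH in CH2Cl2 at −78 °C returns to the route at 17.

**Step 3.**
- What may go wrong: over-oxidation of the terminal alkyne by excess ozone, and loss of the small, volatile aldehyde on isolation.
- Fallback (dihydroxylation and glycol cleavage in place of ozonolysis): the fallback sets out from enyne 4. OsO4 (catalytic) with N-methylmorpholine N-oxide in aqueous acetone dihydroxylates only the trisubstituted alkene to (6R)-2,6-dimethylnon-8-yne-2,3-diol F9. NaIO4 in aqueous THF cleaves the diol and returns to the route at 6, which can be taken into step 4 as a solution.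

## Further compounds

F1 | step 15 | (4R,6R)-4-hydroxy-4,6-dimethyl-14-phenyltetradecan-2-one | CC(=O)C[C@](C)(O)C[C@H](C)CCCCCCCCc1ccccc1
F2 | step 15 | 3,5-dimethyl-5-[(2R)-2-methyl-10-phenyldecyl]-1,2-dioxolan-3-ol (mixture at C3 and C5) | C[C@H](CCCCCCCCc1ccccc1)CC1(C)CC(C)(O)OO1
F3 | step 15 | 3-methoxy-3,5-dimethyl-5-[(2R)-2-methyl-10-phenyldecyl]-1,2-dioxolane (mixture at C3 and C5) | C[C@H](CCCCCCCCc1ccccc1)CC1(C)CC(C)(OC)OO1
F4 | step 15 | ethyl 2-[(3R,5R)-3,5-dimethyl-5-[(2R)-2-methyl-10-phenyldecyl]-1,2-dioxolan-3-yl]acetate (after separation from its ring diastereomers) | C[C@H](CCCCCCCCc1ccccc1)C[C@]1(C)C[C@](C)(CC(=O)OCC)OO1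
F5 | step 10 | (3R,5R)-3,5-dimethyl-13-phenyl-1,3-bis[(triethylsilyl)oxy]tridecane | CC[Si](CC)(CC)OCC[C@](C)(O[Si](CC)(CC)CC)C[C@H](C)CCCCCCCCc1ccccc1
F6 | step 10 | (3R,5R)-3,5-dimethyl-13-phenyl-3-[(triethylsilyl)oxy]tridecanal | O=CC[C@](C)(O[Si](CC)(CC)CC)C[C@H](C)CCCCCCCCc1ccccc1
F7 | step 10 | triethyl{[(4R,6R)-4,6-dimethyl-14-phenyltetradec-1-yn-4-yl]oxy}silane | C#CC[C@](C)(O[Si](CC)(CC)CC)C[C@H](C)CCCCCCCCc1ccccc1
F8 | step 11 | ethyl (2E,5R,7R)-5-hydroxy-3,5,7-trimethyl-15-phenylpentadec-2-enoate | CCOC(=O)/C=C(\C)C[C@](C)(O)C[C@H](C)CCCCCCCCc1ccccc1
F9 | step 3 | (6R)-2,6-dimethylnon-8-yne-2,3-diol (both configurations at C3) | C#CC[C@H](C)CCC(O)C(C)(C)O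
A1 | alternative 1 | 3,5-dimethoxy-3,5-dimethyl-1,2-dioxolane | COC1(C)CC(C)(OC)OO1
A2 | alternative 1 | trimethyl{[3-(trimethylsilyl)prop-1-en-2-yl]oxy}silane | C=C(C[Si](C)(C)C)O[Si](C)(C)C
A3 | alternative 1 | (1R,5S)-1,5-dimethyl-6,7-dioxabicyclo[3.2.1]octan-3-one | O=C1C[C@]2(C)C[C@](C)(C1)OO2
A4 | alternative 2 | 1-ethenyl-1,2-dimethyl-2-[(2R)-2-methyl-10-phenyldecyl]cyclopropane | C[C@H](CCCCCCCCc1ccccc1)CC1(C)CC1(C)C=C
A5 | alternative 2 | (3R,5R)-3-ethenyl-3,5-dimethyl-5-[(2R)-2-methyl-10-phenyldecyl]-1,2-dioxolane | C[C@H](CCCCCCCCc1ccccc1)C[C@]1(C)C[C@](C)(C=C)OO1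
A6 | alternative 3 | (4R)-4-methyl-12-phenyldodecan-2-one | CC(=O)C[C@H](C)CCCCCCCCc1ccccc1
A7 | alternative 3 | triethyl{[(4R)-2-methoxy-4-methyl-12-phenyldodecan-2-yl]peroxy}silane | CC[Si](CC)(CC)OOC(C)(OC)C[C@H](C)CCCCCCCCc1ccccc1
A8 | alternative 3 | methyl 3-methylbut-3-enoate | C=C(C)CC(=O)OC
A9 | alternative 3 | methyl 2-[(3R,5R)-3,5-dimethyl-5-[(2R)-2-methyl-10-phenyldecyl]-1,2-dioxolan-3-yl]acetate | C[C@H](CCCCCCCCc1ccccc1)C[C@]1(C)C[C@](C)(CC(=O)OC)OO1
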